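Locants: phthalide numbering. The unprimed half is the 4,5,6,7-tetrahydrophthalide (carbocycle = ring A, lactone A), with C6 and C7 on the cyclobutane. The primed half holds the quaternary cyclobutane carbons C3a' and C7a', lactone B and the cyclohexene C3a'–C4'–C5'–C6'=C7'–C7a' (ring B).
Cuts: C6'=C7' comes from a C7' enone by reductive 1,3-transposition. The C3a'–C4' and C7a'–C7' bonds are then cut together (Diels–Alder) to 1-siloxybutadiene and a cyclobutene whose C3a'=C7a' bond is both the α,β-bond of butenolide B and a four-ring alkene, so a strained, acceptor-activated dienophile with an open exo face; it is stored as a vicinal dichloride.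
Further back: lactone A from a C7a ketone (C-acylation at C3a, enol triflate, cyclocarbonylation); the cyclobutane from an intramolecular [2+2] photocycloaddition of a dichlorobutenolide pseudo-ester of (R)-cyclohex-2-en-1-ol; lactone B from dichloromaleic anhydride and a butyl Grignard reagent.
Forward order of rings: lactone B, ring A carbocycle (bought in), cyclobutane with a temporary tetrahydrofuran acetal ring (opened again in step 4), lactone A, ring B last.
Stereochemistry: the (R)-carbinol centre of the cyclohexenol is relayed through the five-membered acetal tether to C6 and C7 and then oxidised away; C3a' and C7a' arise in the cycloaddition on the face anti to ring A; both Z-ylidenes are the thermodynamically preferred enol-lactone isomers.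

Key step: step 9

Assumption: (R)-cyclohex-2-en-1-ol and (E)-1-(trimethylsiloxy)buta-1,3-diene are taken as catalogue compounds; pseudo-acid 3 is drawn as its ring tautomer and keto acids 7 and 8 as their open tautomers.

Step 1
Reactants: 1 dichloromaleic anhydride, 2 n-butylmagnesium bromide
Product: 3 (±)-5-butyl-3,4-dichloro-5-hydroxyfuran-2(5H)-one
Conditions: n-BuMgBr (1.05 equiv, inverse addition), THF, −78 °C; then 1 M HCl
Reagents that add atoms: none
Why: Grignard mono-addition to a symmetric cyclic anhydride (no regiochemical issue) should stop at the keto-carboxylate stage at low temperature and give the γ-hydroxybutenolide (pseudo-acid) on acidification, its hemiketal centre being racemic and equilibrated in step 2.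

Step 2
Reactants: 3 (±)-5-butyl-3,4-dichloro-5-hydroxyfuran-2(5H)-one, 4 (R)-cyclohex-2-en-1-ol
Product: 5 (5S)-5-butyl-3,4-dichloro-5-[(1R)-cyclohex-2-en-1-yloxy]furan-2(5H)-one
Conditions: CSA (10 mol %), 4 Å molecular sieves, CH2Cl2, rt; chromatography; the (5R)-epimer is returned to the same conditions
Reagents that add atoms: none
Why: Acid-catalysed pseudo-esterification (acetal formation through the furanone oxocarbenium ion, the allylic C–O bond of 4 staying intact so its configuration is kept) should give both acetal epimers, which interconvert under the acid, and only the (5S) epimer can fold into the cis-fused adduct of step 3.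

Step 3
Reactants: 5 (5S)-5-butyl-3,4-dichloro-5-[(1R)-cyclohex-2-en-1-yloxy]furan-2(5H)-one
Product: 6 tetracyclic photoadduct (cyclobutane C6–C7–C3a'–C7a' cis-fused to the cyclohexane, to the tetrahydrofuran C7–C7a–O–C3'–C3a' and to the dichloro γ-lactone; both chlorines anti to the three rings)
Conditions: hν (300 nm), acetone (solvent and triplet sensitiser), 0.01 M, degassed, rt
Reagents that add atoms: none
Why: Intramolecular enone–alkene [2+2] photocycloaddition of a 1,6-diene (rule of five: C3a'–C7 closes the five-membered acetal ring first, then C7a'–C6) fixes the head-to-tail regiochemistry through the tether, and the obligatory cis fusion of the new tetrahydrofuran to the cyclohexane puts the cyclobutane on the alkene face syn to the (R)-carbinol oxygen, which sets C6 and C7.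

Step 4
Reactants: 6 tetracyclic photoadduct
Product: 8 C7a-keto acid (7,8-dichloro-2-oxo-8-pentanoylbicyclo[4.2.0]octane-7-carboxylic acid; carboxyl on C7a', pentanoyl on C3a', both syn to the six-membered ring), via hydroxy keto acid 7 (not isolated)
Conditions: CrO3, H2SO4, H2O, acetone, 0 °C to rt
Reagents that add atoms: water, O
Why: Jones oxidation, in which the aqueous acid opens the pseudo-ester acetal (carboxylate as leaving group) and the freed secondary alcohol is oxidised at once to the C7a ketone, which should pull the otherwise unfavourable acetal equilibrium over without touching a stereocentre that is kept.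

Step 5
Reactants: 8 C7a-keto acid
Product: 9 keto enol lactone ((Z)-butylidene lactone B fused to the 3a',7a'-dichlorocyclobutane; ring A as C7a ketone)
Conditions: (CF3CO)2O, CH2Cl2, 0 °C to rt
Reagents that add atoms: none
Why: Enol lactonisation of a cis γ-keto acid through its mixed anhydride and pseudo-acid trifluoroacetate, in which the quaternary C3a' allows only the exocyclic alkene and the acid formed should equilibrate it to the Z isomer (propyl anti to C3a').

Step 6
Reactants: 9 keto enol lactone, 10 pentanoyl chloride
Product: 11 C3a-pentanoyl β-diketone (endocyclic enol, OH on C7a)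
Conditions: LiN(SiMe3)2 (2.1 equiv), THF, −78 °C; then 10, −78 °C; then 1 M HCl
Reagents that add atoms: none
Why: Crossed Claisen C-acylation of the kinetic lithium enolate, formed at the unhindered C3a methylene and not at the ring-fusion methine C7 (whose enolate could expel the β-chloride), with the second equivalent of base taking up the more acidic β-diketone.

Step 7
Reactants: 11 C3a-pentanoyl β-diketone
Product: 12 C7a enol triflate (β-triflyloxy enone; C7a=C3a in ring A, pentanoyl on C3a)
Conditions: Tf2O, Et3N, CH2Cl2, −78 °C
Reagents that add atoms: trifluoromethanesulfonic anhydride, O=S(=O)(OS(=O)(=O)C(F)(F)F)C(F)(F)F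
Why: O-Sulfonylation of a β-diketone enolate, expected at the ring oxygen because 2-acylcyclohexanones enolise endocyclically, gives the β-triflyloxy enone with the cis geometry fixed by the ring.

Step 8
Reactants: 12 C7a enol triflate
Product: 13 3a',7a'-dichloro bis-lactone (lactones A and B closed, both (Z)-butylidene; chlorines cis and anti to ring A)
Conditions: PdCl2(PPh3)2 (5 mol %), CO (1 atm), Et3N, MeCN, 60 °C
Reagents that add atoms: carbon monoxide, [C-]#[O+]
Why: Palladium-catalysed cyclocarbonylation of a cis-β-(pseudo)halo enone (oxidative addition of zerovalent palladium to the vinyl triflate, CO insertion, capture of the acylpalladium by the enol oxygen of the pentanoyl group) should close lactone A as the ylidene butenolide, whose Z geometry (propyl syn to the ring oxygen, away from C4) is the favoured one.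

Step 9
Reactants: 13 3a',7a'-dichloro bis-lactone, 14 (E)-1-(trimethylsiloxy)buta-1,3-diene
Product: 17 7'-hydroxy cycloadduct (ring B closed with C5'=C6'; OH on C7' cis to C1'), via cyclobutene bis-butenolide 15 (not isolated), via silyl ether cycloadduct 16 (not isolated)
Conditions: Zn–Cu couple (activated, 3 equiv), 14 (5 equiv), THF, 0 °C to rt; then AcOH, THF, H2O, rt
Reagents that add atoms: none
Why: Proposed new method: zinc inserts into the C–Cl bond α to the lactone B carbonyl of 13 and the zinc enolate expels the β-chloride, unveiling cyclobutene 15, whose C3a'=C7a' bond is both the α,β-bond of butenolide B and a four-ring alkene and is therefore a strained, acceptor-activated dienophile that is trapped as it forms; the closest known reaction types are the zinc dechlorination of 1,2-dichlorocyclobutane-1,2-dicarbonyl compounds and the Diels–Alder reactions of cyclobut-1-ene-1,2-dicarboxylic anhydride and its esters, a cyclobutene-fused γ-ylidenebutenolide not having been used in this way. Ring B is closed by a thermal [4+2] cycloaddition, suprafacial on both partners and concerted but asynchronous (C3a'–C4' bond leading, the ZnCl2 formed acting as Lewis acid), which makes the C3a'–C4' and C7a'–C7' bonds. C3a' and C7a' become stereocentres together: their cis relation follows from the suprafacial addition, and their sense from approach of the diene to the exo face of the cis-bicyclo[4.2.0]oct-7-ene, anti to ring A and syn to H6 and H7, which places ring B anti and lactone B syn to ring A as the target requires. C7' is set by the endo orientation of the lactone carbonyl (siloxy cis to C1') and is erased in step 10. The step needs ortho regioselectivity (siloxy-bearing carbon to C7a'), secured by the match of the butenolide β-carbon C3a' with the CH2 terminus of the 1-siloxydiene, and chemoselectivity for the strained alkene over the unstrained tetrasubstituted C3a=C7a bond and the electron-rich ylidenes. Mild acid on work-up should cleave the trimethylsilyl ether to alcohol 17.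

Step 10
Reactants: 17 7'-hydroxy cycloadduct
Product: 18 7'-oxo enone (C5'=C6'–C7'=O)
Conditions: Dess–Martin periodinane, NaHCO3, CH2Cl2, 0 °C to rt
Reagents that add atoms: none
Why: Dess–Martin oxidation of the secondary allylic alcohol under buffered, non-nucleophilic conditions should leave both enol lactones intact and removes the C7' stereocentre.

Step 11
Reactants: 18 7'-oxo enone
Product: 21 target dimer (CNP0371639.2), via tosylhydrazone 19 (not isolated), via allylic diazene 20 (not isolated)
Conditions: TsNHNH2, AcOH (cat.), EtOH, 50 °C; then catecholborane, CHCl3, 0 °C; then NaOAc·3H2O, 60 °C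
Reagents that add atoms: none
Why: Reductive 1,3-transposition of an enone through its tosylhydrazone (1,2-hydride addition by catecholborane, loss of sulfinate, retro-ene loss of N2 from the allylic diazene) moves the double bond to C6'=C7' and delivers hydrogen to C5', the regiochemistry being dictated by the mechanism and no stereocentre being formed.

Compound list
1 | dichloromaleic anhydride | O=C1OC(=O)C(Cl)=C1Cl | starting material
2 | n-butylmagnesium bromide | CCCC[Mg]Br | starting material
3 | (±)-5-butyl-3,4-dichloro-5-hydroxyfuran-2(5H)-one | CCCCC1(O)OC(=O)C(Cl)=C1Cl | intermediate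
4 | (R)-cyclohex-2-en-1-ol | O[C@H]1C=CCCC1 | starting material
5 | (5S)-5-butyl-3,4-dichloro-5-[(1R)-cyclohex-2-en-1-yloxy]furan-2(5H)-one | CCCC[C@]1(O[C@H]2C=CCCC2)OC(=O)C(Cl)=C1Cl | intermediate
6 | tetracyclic photoadduct (acetal-bridged 3a',7a'-dichloro lactone; all ring fusions cis; chlorines anti to the rings) | CCCC[C@@]12O[C@@H]3CCC[C@H]4[C@@H]3[C@]1(Cl)[C@@]4(Cl)C(=O)O2 | intermediate
7 | hydroxy keto acid (7,8-dichloro-2-hydroxy-8-pentanoylbicyclo[4.2.0]octane-7-carboxylic acid) | O[C@@H]1CCC[C@H]2[C@@H]1[C@@](Cl)(C(=O)CCCC)[C@@]2(Cl)C(=O)O | intermediate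
8 | C7a-keto acid (7,8-dichloro-2-oxo-8-pentanoylbicyclo[4.2.0]octane-7-carboxylic acid) | O=C1CCC[C@H]2[C@@H]1[C@@](Cl)(C(=O)CCCC)[C@@]2(Cl)C(=O)O | intermediate
9 | keto enol lactone ((Z)-butylidene lactone B on the dichlorocyclobutane, C7a ketone) | O=C1CCC[C@H]2[C@@H]1[C@]3(Cl)[C@@]2(Cl)C(=O)O/C3=C\CCC | intermediate
10 | pentanoyl chloride | CCCCC(Cl)=O | starting material
11 | C3a-pentanoyl β-diketone (enol form) | OC1=C(C(=O)CCCC)CC[C@H]2[C@@H]1[C@]3(Cl)[C@@]2(Cl)C(=O)O/C3=C\CCC | intermediate
12 | C7a enol triflate | FC(F)(F)S(=O)(=O)OC1=C(C(=O)CCCC)CC[C@H]2[C@@H]1[C@]3(Cl)[C@@]2(Cl)C(=O)O/C3=C\CCC | intermediate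
13 | 3a',7a'-dichloro bis-lactone | CCC/C=C1\OC(=O)C2=C1CC[C@H]1[C@@H]2[C@]2(Cl)[C@@]1(Cl)C(=O)O/C2=C\CCC | intermediate
14 | (E)-1-(trimethylsiloxy)buta-1,3-diene | C=C/C=C/O[Si](C)(C)C | starting material
15 | cyclobutene bis-butenolide (C3a'=C7a') | CCC/C=C1\OC(=O)C2=C1CC[C@H]1[C@@H]2C2=C1C(=O)O/C2=C\CCC | intermediate
16 | silyl ether cycloadduct (7'-trimethylsiloxy, C5'=C6') | CCC/C=C1\OC(=O)C2=C1CC[C@H]1[C@@H]2[C@]23CC=C[C@@H](O[Si](C)(C)C)[C@]12C(=O)O/C3=C\CCC | intermediate
17 | 7'-hydroxy cycloadduct | CCC/C=C1\OC(=O)C2=C1CC[C@H]1[C@@H]2[C@]23CC=C[C@@H](O)[C@]12C(=O)O/C3=C\CCC | intermediate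
18 | 7'-oxo enone | CCC/C=C1\OC(=O)C2=C1CC[C@H]1[C@@H]2[C@]23CC=CC(=O)[C@]12C(=O)O/C3=C\CCC | intermediate
19 | tosylhydrazone of 18 | CCC/C=C1\OC(=O)C2=C1CC[C@H]1[C@@H]2[C@]23CC=CC(=NNS(=O)(=O)c4ccc(C)cc4)[C@]12C(=O)O/C3=C\CCC | intermediate
20 | C7' allylic diazene (either C7' epimer) | CCC/C=C1\OC(=O)C2=C1CC[C@H]1[C@@H]2[C@]23CC=CC(N=N)[C@]12C(=O)O/C3=C\CCC | intermediate
21 | target dimer (rings A and B anti across the cis-fused cyclobutane, lactone B syn to ring A, both ylidenes Z) | CCC/C=C1\OC(=O)C2=C1CC[C@H]1[C@@H]2[C@]23CCC=C[C@]12C(=O)O/C3=C\CCC | target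

Total step count: 11. Longest linear sequence: 11 steps (1 to 21).

Steps most likely to fail

Step 9. The strained cyclobutene 15 may oligomerise, or the siloxydiene may add only in a Michael sense or in the wrong orientation, before ring B closes. The fallback sets out from 13 and builds ring B stepwise with established chemistry. 13 is dechlorinated with zinc at low temperature and the cold solution of 15 is run into but-3-enylmagnesium bromide with CuBr·SMe2 (conjugate addition at C3a' on the face anti to ring A). The magnesium enolate is trapped at C7a' with acetaldehyde to give the 3a'-(but-3-enyl)-7a'-(1-hydroxyethyl) lactone F1. Dehydration with Burgess reagent gives the 3a'-(but-3-enyl)-7a'-vinyl lactone F2. Ring-closing metathesis with the second-generation Grubbs catalyst, RuCl2(=CHPh)(PCy3)(H2IMes), then forms the C6'=C7' bond directly and rejoins the route at 21.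

Step 8. The enol oxygen may fail to capture the acylpalladium intermediate, so that reduction of the triflate competes. The fallback sets out from 12 and intercepts the acyl group intermolecularly: Pd(OAc)2, dppp, CO, 2-(trimethylsilyl)ethanol and iPr2NEt give the 2-(trimethylsilyl)ethyl keto ester F3. Trifluoroacetic acid followed by (CF3CO)2O then frees the γ-keto acid and closes lactone A by the acid-mediated enol lactonisation already used in step 5, rejoining at 13.

Step 11. Condensation at the hindered, cross-conjugated ketone may be slow, and the sulfonylhydrazide may open an enol lactone instead. The fallback sets out from 18: conjugate reduction with LiBH(s-Bu)3 at −78 °C and trapping of the enolate with PhNTf2 give the C7' enol triflate F4, the only possible regioisomer because C7a' is quaternary. Hydrogenolysis with Pd(OAc)2, PPh3 and Bu3N·HCO2H in DMF then gives the C6'=C7' alkene and rejoins the route at 21.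

Further compounds
F1 | step 9 | 3a'-(but-3-enyl)-7a'-(1-hydroxyethyl) lactone (carbinol epimers) | CCC/C=C1\OC(=O)C2=C1CC[C@H]1[C@@H]2[C@]2(CCC=C)[C@@]1(C(C)O)C(=O)O/C2=C\CCC
F2 | step 9 | 3a'-(but-3-enyl)-7a'-vinyl lactone | CCC/C=C1\OC(=O)C2=C1CC[C@H]1[C@@H]2[C@]2(CCC=C)[C@@]1(C=C)C(=O)O/C2=C\CCC
F3 | step 8 | 2-(trimethylsilyl)ethyl keto ester (ester on C7a, pentanoyl on C3a) | C[Si](C)(C)CCOC(=O)C1=C(C(=O)CCCC)CC[C@H]2[C@@H]1[C@]3(Cl)[C@@]2(Cl)C(=O)O/C3=C\CCC
F4 | step 11 | C7' enol triflate (C6'=C7') | CCC/C=C1\OC(=O)C2=C1CC[C@H]1[C@@H]2[C@]23CCC=C(OS(=O)(=O)C(F)(F)F)[C@]12C(=O)O/C3=C\CCC
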